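The numbers in the tables are calculated from invented constants; scatter was added.

the same everywhere: free catalyst 65 µM; second catalyst 0.13 mM

| flask | substrate | coupling partner | temperature | remark | time |
|---|---|---|---|---|---|
| north | 0.0083 M | 0.0156 M (fed, over 40 min) | 75 °C | run made earlier |  |
| west | 0.011 M | 0.0156 M (fed, over 40 min) | 86 °C | run made earlier |  |
| south | 0.012 M | 0.0156 M (fed, over 40 min) | 75 °C | run made earlier |  |
| dawn | 0.0080 M | 0.0156 M | 80 °C | everything together at the start | 2.0 h |
| dusk | 0.013 M | 0.0156 M (fed, over 40 min) | 80 °C |  | 2.0 h |

- north (time / min: product / %, substrate / %): 8.00: 4.6, 49.3; 20.0: 28.6, 16.8; 40.0: 68.0, 2.8; 60.0: 81.0, 0.8; 80.0: 84.7, 0.2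
- west (time / min: product / %, substrate / %): 6.00: 3.7, 43.4; 12.0: 13.4, 18.1; 25.0: 37.2, 3.1; 40.0: 60.8, 0.1; 80.0: 68.1, 0
- south (time / min: product / %, substrate / %): 8.00: 4.2, 49.1; 20.0: 25.5, 17.7; 40.0: 60.6, 2.3; 60.0: 74.5, 0.6; 80.0: 74.8, 0

(readings scatter by 0.5 percentage points)

- the winner by amount of product, in percent of the substrate charged; "neither" if no more than 2 percentage points parts them (dawn / dusk / neither)
- how much product is there at the end, in percent of the substrate charged: dawn
- how much product is there at the end, in percent of the substrate charged: dusk



Late in the south run substrate stands at 0% and product has flattened at 74.8%, or 8.98 mM, less than the 0.0156 M of coupling partner fed, so the reckoning here takes the partner to be lost by a decay of its own and the remaining substrate to wait as an open intermediate. If coupling is pseudo-first-order in partner, with a rate constant proportional to the open intermediate, and decay ignores that intermediate, then integrating the split of the partner gives, once substrate and partner are gone: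

selectivity factor = ln[substrate charged / (substrate charged − product)] / (partner charged − product)

The plateaus give 0.219 mM⁻¹ in the north run and 0.208 mM⁻¹ in the south run, both at 75 °C, and 0.141 mM⁻¹ in the west run at 86 °C. The mean of the two temperatures, 0.177 mM⁻¹, serves as the selectivity factor of a fed flask at 80 °C.

For dawn to draw level with dusk near a yield of 0.7, dawn needs a factor of 0.120 mM⁻¹, which is a share 0.679 of the fed value. One pass from that yield gives dusk, fed like the earlier runs:

yield = 1 − exp[−factor × (partner charged − product)] = 68.4%

Dawn has its partner present from the start. In the north run substrate falls with a time constant of 11.1 min, and product closes on its plateau after the feed with 13.3 min. Taking those two times over to dawn as an estimate, the reckoning here puts the intermediate's average at a share 0.543 of its full level during the partner's life, less than the share needed. The estimated factor for dawn is then 0.0963 mM⁻¹, and one pass gives 61.8%.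

The forecast named dusk, with 62% (52% to 72%) for dawn and 69% (64% to 74%) for dusk, holding that in dawn “all partner is present while little intermediate exists”.

Dusk gives 68.6% and dawn 59.4%, so dusk wins. At its end dusk holds 31.3% as open intermediate. Put through the formula, the dusk result reads 0.174 mM⁻¹ and the dawn result 0.0831 mM⁻¹, a share 0.469 of the fed value, where a tie near 0.7 asked for 0.679.

    substrate + free catalyst → free catalyst + open intermediate (k = 27.9 L mol⁻¹ s⁻¹, Ea = 43.0 kJ mol⁻¹)
    coupling partner + catalyst intermediate → second catalyst + product (k = 104 L mol⁻¹ s⁻¹, Ea = 53.0 kJ mol⁻¹)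
    second catalyst + open intermediate ⇌ catalyst intermediate (K = 21.8 L mol⁻¹, k = 60.8 L mol⁻¹ s⁻¹, Ea = 52.0 kJ mol⁻¹, ΔH = −17.0 kJ mol⁻¹)
    coupling partner → decomposed reagent (k = 0.00117 s⁻¹, Ea = 94.0 kJ mol⁻¹)
    (constants at 80 °C)

The neighbour flask is dawn with 0.027 M of coupling partner. Keeping the dawn factor, two passes of the yield formula give 81.4%, and the computed flask gives 78.8%.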